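**Retrosynthetic overview**
1. Cut the prenyl–C6 bond last. The quaternary centre comes from a palladium-catalysed asymmetric dearomative prenylation of a fully substituted aromatic acylphloroglucinol.
2. Cut C2'–C6' of the cyclopentane. The precursor is the 2',3'-epoxygeranyl arene, closed by an epoxide-triggered epoxide–olefin cyclisation run as a cobalt radical process, so the epoxide opens at C2'.
3. Cut aryl–C1'. This bond comes from reductive alkylation of 3-methylphlorisovalerophenone with (2R,3S)-2,3-epoxygeranial.
4. The epoxy aldehyde comes from geraniol (Sharpless epoxidation, then oxidation). The arene comes from 2-methylphloroglucinol and isovaleryl chloride.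
5. Ring order: six-membered ring A is bought as the arene, cyclopentane ring B is formed in step 5, and ring A is dearomatised in step 6.

Assumption: the presumed biosynthesis is 2',3'-epoxidation of the geranyl chain of the acylphloroglucinol, then C2'–C6' closure and loss of a C8' hydrogen to give the isopropenyl group.
Assumption: the (R,R) ligand in step 6 gives the (6S) centre; if the sense is opposite, the equally available (S,S) ligand is used.

**Step 1**
Reactants: 1 2-methylphloroglucinol; 2 isovaleryl chloride
Product: 3 3-methyl-1-(2,4,6-trihydroxy-3-methylphenyl)butan-1-one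
Conditions: AlCl3 (3.5 equiv), CH2Cl2/PhNO2, 0 to 45 °C; ice/HCl quench
Reagents that add atoms: none
Why: Friedel–Crafts C-acylation of the electron-rich triol, where the two free ring positions are equivalent by symmetry and the first acyl group deactivates the ring against a second one; no stereocentre is formed.

**Step 2**
Reactants: 4 geraniol
Product: 5 (2S,3S)-2,3-epoxygeraniol
Conditions: Ti(OiPr)4 (5 mol%), L-(+)-DET (7 mol%), TBHP (1.5 equiv), 4 Å MS, CH2Cl2, −20 °C
Reagents that add atoms: tert-butyl hydroperoxide, CC(C)(C)OO
Why: Katsuki–Sharpless asymmetric epoxidation, in which the allylic hydroxyl binds the titanium tartrate so that only the 2,3-alkene reacts, and L-(+)-DET delivers oxygen to the face giving the (2S,3S) epoxide (about 95% ee), which fixes the later carbinol centre C3'.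

**Step 3**
Reactants: 5 (2S,3S)-2,3-epoxygeraniol
Product: 6 (2R,3S)-3-methyl-3-(4-methylpent-3-en-1-yl)oxirane-2-carbaldehyde
Conditions: TEMPO (10 mol%), PhI(OAc)2 (1.1 equiv), CH2Cl2, 20 °C
Reagents that add atoms: none
Why: Oxoammonium (TEMPO) oxidation of the primary alcohol stops at the aldehyde and leaves the epoxide and the trisubstituted alkene alone; the descriptor at C2 changes only through CIP priorities.

**Step 4**
Reactants: 3 3-methyl-1-(2,4,6-trihydroxy-3-methylphenyl)butan-1-one; 6 (2R,3S)-epoxygeranial
Product: 8 1-[2,4,6-trihydroxy-3-methyl-5-{[(2S,3S)-3-methyl-3-(4-methylpent-3-en-1-yl)oxiran-2-yl]methyl}phenyl]-3-methylbutan-1-one, via ortho-quinone methide 7 (not isolated)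
Conditions: L-proline (20 mol%), Hantzsch ester (1.2 equiv), MeCN, 20 °C, 3 h; quick filtration through neutral alumina, used at once
Reagents that add atoms: none
Why: Three-component reductive alkylation, in which an amine-catalysed Knoevenagel/Mannich-type condensation at the only free ring carbon gives 7, and 7 takes hydride from the Hantzsch ester at C1' faster than it adds a second arene; both epoxide centres are untouched.

**Step 5**
Reactants: 8 2',3'-epoxygeranyl arene
Product: 9 1-[2,4,6-trihydroxy-3-{[(1R,2S,5S)-2-hydroxy-2-methyl-5-(prop-1-en-2-yl)cyclopentyl]methyl}-5-methylphenyl]-3-methylbutan-1-one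
Conditions: vitamin B12 (cyanocobalamin, C63H88CoN14O14P, 5 mol%), Zn dust (20 mol%), NH4Cl (20 mol%), degassed MeCN/MeOH 4:1, blue LEDs, 20 °C
Reagents that add atoms: none
Why: Proposed new method: monovalent cobalt made from the corrin by Zn is a soft supernucleophile that should open the trisubstituted epoxide by SN2 attack at the secondary carbon C2' (contra-Markovnikov, and faster than the neutral flanking phenols can attack); visible light then breaks the weak secondary Co–C bond to give a β-hydroxyalkyl radical in which the Sharpless-derived centre C3' (S) is untouched; 5-exo-trig closure onto the 6',7'-alkene through a chair-like Beckwith–Houk transition state places CH2Ar anti to the C3' methyl and anti to the new C7' radical centre (this sets C2' as R and C6' as S, expected about 4:1, with minor isomers removed by chromatography); divalent cobalt then takes a methyl hydrogen from the tertiary radical (dehydrocobaltation) to give the isopropenyl group and, after proton transfer to the alkoxide, the monovalent catalyst again, so the step is a redox-neutral isomerisation; the closest known reaction types are cobalt-mediated radical cyclisation–dehydrocobaltation of alkyl halides, vitamin B12-catalysed epoxide opening at the less substituted carbon, and cobalt-catalysed Heck-type epoxide–alkene coupling.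

**Step 6**
Reactants: 9 aromatic cyclopentanol; 10 prenyl acetate
Product: 11 (6S)-3,5-dihydroxy-4-{[(1R,2S,5S)-2-hydroxy-2-methyl-5-(prop-1-en-2-yl)cyclopentyl]methyl}-6-methyl-2-(3-methylbutanoyl)-6-(3-methylbut-2-en-1-yl)cyclohexa-2,4-dien-1-one (target)
Conditions: Pd2(dba)3·CHCl3 (2.5 mol%), (R,R)-DACH-phenyl Trost ligand (7.5 mol%), 10 (1.0 equiv), Et3N (2.2 equiv), CH2Cl2, 0 to 20 °C; 1 M HCl wash
Reagents that add atoms: none
Why: Tsuji–Trost asymmetric allylic alkylation run as a dearomatisation, in which the ammonium phenolate attacks the unsubstituted terminus of the π-prenyl palladium complex through the methyl-bearing ring carbon (less hindered than the carbon carrying the cyclopentylmethyl group), O-prenyl ethers re-ionise and funnel to the C-alkylated vinylogous acid, and the chiral pocket of the ligand chooses the ring face, so the quaternary centre is set as S under catalyst control; material from the minor enantiomer of 5 ends up as a separable diastereomer.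

**Compound list**
1 | 2-methylphloroglucinol (2-methylbenzene-1,3,5-triol) | Cc1c(O)cc(O)cc1O | starting material
2 | isovaleryl chloride | CC(C)CC(=O)Cl | starting material
3 | 3-methyl-1-(2,4,6-trihydroxy-3-methylphenyl)butan-1-one | CC(C)CC(=O)c1c(O)cc(O)c(C)c1O | intermediate
4 | geraniol | CC(C)=CCC/C(C)=C/CO | starting material
5 | (2S,3S)-2,3-epoxygeraniol | OC[C@@H]1O[C@@]1(C)CCC=C(C)C | intermediate
6 | (2R,3S)-2,3-epoxygeranial | O=C[C@@H]1O[C@@]1(C)CCC=C(C)C | intermediate
7 | ortho-quinone methide from 3 and 6 (exocyclic alkene geometry open) | O=C1C(C)=C(O)C(C(=O)CC(C)C)=C(O)C1=C[C@@H]2O[C@@]2(C)CCC=C(C)C | intermediate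
8 | (2'S,3'S)-2',3'-epoxygeranyl arene | CC(C)CC(=O)c1c(O)c(C)c(O)c(C[C@@H]2O[C@@]2(C)CCC=C(C)C)c1O | intermediate
9 | aromatic cyclopentanol, (1R,2S,5S) in the cyclopentane | C=C(C)[C@H]1CC[C@](C)(O)[C@@H]1Cc2c(O)c(C)c(O)c(C(=O)CC(C)C)c2O | intermediate
10 | prenyl acetate | CC(=O)OCC=C(C)C | starting material
11 | CNP0139230.1 | C=C(C)[C@H]1CC[C@](C)(O)[C@@H]1CC1=C(O)[C@](C)(CC=C(C)C)C(=O)C(C(=O)CC(C)C)=C1O | target

**Totals**
Total step count: 6.
Longest linear sequence: 5 (4 → 5 → 6 → 8 → 9 → 11).

**Steps most likely to fail**

Step 5.
- Risks: the corrin may be too bulky for the hindered C2'. The β-hydroxyalkyl cobalt species may collapse to the deoxygenated alkene or to the allylic alcohol. The phenols may open the epoxide first.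
- Fallback: this sets out from 3 and gives up the C2'–C6' closure for a chiral-pool aldol closure of C2'–C3'. Purchased (S)-(−)-limonene is cleaved at its ring alkene (1 equiv O3, then Me2S) to (3S)-6-oxo-3-(prop-1-en-2-yl)heptanal F2. A mild, reversible 5-enolexo intramolecular aldol addition, stopped before dehydration, gives the thermodynamically preferred (1R,2S,5S)-2-hydroxy-2-methyl-5-(prop-1-en-2-yl)cyclopentane-1-carbaldehyde F1. Reductive alkylation of 3 with F1 (proline, Hantzsch ester) comes back to the route at 9.

Step 4.
- Risks: the flanking phenols may open the epoxide to a dihydrobenzofuran or chromanol. A second arene may add to 7.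
- Fallback: this sets out from 6 and closes ring B before the arene is present. The same cobalt/light cycloisomerisation is applied to 6, where attack at C2 is favoured both as the less substituted carbon and as the carbon next to the formyl group. It gives (1R,2S,5S)-2-hydroxy-2-methyl-5-(prop-1-en-2-yl)cyclopentane-1-carbaldehyde F1, whose formyl-bearing centre can equilibrate to the all-trans arrangement. F1 is then joined to 3 by the proline/Hantzsch ester reductive alkylation, and the route is rejoined at 9.

Step 6.
- Risks: the ligand may give low face selectivity. Attack may occur at the other substituted ring carbon. A second prenylation may follow the first.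
- Fallback: this sets out from 9 and drops catalyst control. A plain SN2 dearomative alkylation (prenyl bromide, aqueous KOH/MeOH, 0 °C) gives 11 together with its (6R) epimer F3. Because the cyclopentane is already enantiopure, the two are diastereomers and are separated by preparative HPLC, which arrives at 11.

**Further compounds**
F1 | step 4 | (1R,2S,5S)-2-hydroxy-2-methyl-5-(prop-1-en-2-yl)cyclopentane-1-carbaldehyde | C=C(C)[C@H]1CC[C@](C)(O)[C@@H]1C=O
F2 | step 5 | (3S)-6-oxo-3-(prop-1-en-2-yl)heptanal | C=C(C)[C@H](CC=O)CCC(C)=O
F3 | step 6 | (6R) epimer of 11 | C=C(C)[C@H]1CC[C@](C)(O)[C@@H]1CC1=C(O)[C@@](C)(CC=C(C)C)C(=O)C(C(=O)CC(C)C)=C1O
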